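The earlier runs and the new flask come from a simulation with constants of no real substance; the scatter is artificial.

Time stops helping the south-west flask early: Je, the product, reads 49.3% of the Ja (substrate) charged at 12.0 min and 50.2% at 40.0 min. Jb is the reagent, Jd the catalyst as charged and Jc its working form.

| flask | Ja | Jb | Jd | temperature | remark | time |
|---|---|---|---|---|---|---|
| south-west | 0.20 M | 0.10 M | 1 mM | 25 °C | the very flask that is asked about, followed so far |  |
| north-east | 0.10 M | 0.10 M | 1 mM | 31 °C | run made earlier |  |
| flask | 0.20 M | 0.100 M | 1.0 mM | 25 °C |  | 1.0 h |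

south-west run (percent of the Ja charged)

| time / min | Je / % | Ja / % |
|---|---|---|
| 3.00 | 37.5 | 61.8 |
| 5.00 | 45.3 | 55.6 |
| 8.00 | 48.3 | 50.6 |
| 12.0 | 49.3 | 49.2 |
| 20.0 | 50.0 | 50.5 |
| 40.0 | 50.2 | 50.0 |

north-east run (percent of the Ja charged)

| time / min | Je / % | Ja / % |
|---|---|---|
| 1.00 | 27.3 | 74.2 |
| 1.50 | 39.0 | 61.3 |
| 2.50 | 54.1 | 45.7 |
| 4.00 | 66.2 | 32.5 |
| 8.00 | 81.0 | 19.0 |
| 12.0 | 86.5 | 13.1 |

- green: at 1.0 h add Jb, 50.0% of the amount charged, then wait 2.0 h
- teal: at 1.0 h raise the temperature by 10 K, then wait 2.0 h
- grey: change nothing and wait 2.0 h more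
- red: at 1.0 h take out 90% of the Je then present, then wait 2.0 h
- violet: at 1.0 h add Jd, 50.0% of the amount charged, then wait 2.0 h

1. Je, in percent of the Ja first charged, at 1.0 h
2. the option that brings most further Je ("none" if no option brings more than 2 percentage points) (green / teal / grey / red / violet / none)
3. Je present, with what was taken out counted in, in percent of the Ja first charged, after teal
4. Je present, with what was taken out counted in, in percent of the Ja first charged, after violet

- removed Je is counted in
- steps thought possible: Ja + Jb + Jc -> Jc + Je; Jd -> Jc
- additions bring no volume worth counting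

Read the south-west table row by row. Ja and Je add up to 99.3% in the first row and 100% in the last, so the Ja lost appears as Je. The last rows are flat, so ask what stops Je there.

Divide the rate of loss of Ja by the rate of loss of Jb. In the listed step Ja + Jb + Jc → Jc + Je this ratio is one at every moment, so time drops out and each Je costs one Jb. In the south-west flask Jb, charged at less than Ja, is the limiting reagent, and Je can reach 50.0% of the Ja charged. Call this the ceiling: the Jb charged divided by the Ja charged, where Jb is not the larger charge. It comes from the charges, and the plateau reading stands on it within the scatter of 0.5 percentage points. In the north-east table the ceiling is 100%, and Je passes the south-west plateau to reach 86.5%, still rising.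

My reckoning follows. The plateau is reached by 40.0 min, earlier than 1.0 h, so Je at 1.0 h is the ceiling. Teal, grey, red and violet add no Jb, so they leave the ceiling where it is. Green raises the ceiling to 75.0%.

The forecast gives 50% (49.5% to 50.5%), names green, and puts teal at 50% and violet at 50%, each from 49.4% to 50.8%. Its ground is that “no Jb remains”.

The flask gives 50.0% at 1.0 h; green is best, teal gives 50.0% and violet 50.0%.

    Ja + Jb + Jc → Jc + Je (k = 4140 M⁻² min⁻¹, Ea = 38.0 kJ mol⁻¹)
    Jd → Jc (k = 1.48 min⁻¹, Ea = 76.0 kJ mol⁻¹)
    (constants at 25 °C)

The consumption of Jb holds the flask at its ceiling of 50.0%: with that consumption taken away, the same flask reaches 100% at 1.0 h. Green lifts the ceiling of the flask by 25 points, and it brings 25 points. A neighbour flask, charged with 0.025 M of Jb, has a ceiling of 12.5% and gives 12.5%.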